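**Retrosynthetic overview**

- The target is reached by fluoride removal of four triisopropylsilyl (TIPS) ethers from its tetra-silyl ether.
- The benzene ring of the dihydrobenzofuran (ring A) is built around acetylacetone instead of being taken from a resorcinol. C3a is the central carbon of acetylacetone, C4/C5 and C7a/C7 are its two acetyl groups, and C6 with the styryl arm is the ester carbon of a ferulate. The two oxygens therefore sit 1,3 about C3a by construction.
- The dihydrofuran ring comes from a [4+1] annulation of a chiral benzylic sulfonium ylide (C2 with the guaiacyl group) onto the arylidene-acetylacetone (C3 with the resorcinol-type aryl). This sets C2/C3 trans and in the absolute sense.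
- Ring order: dihydrofuran first, benzene ring A second, both in one flask (ylide annulation, then Claisen acylation and vinylogous aldol aromatisation).
- Building blocks: 3,5-dihydroxybenzaldehyde, acetylacetone, vanillin and methyl ferulate.

Assumption: (2R,5R)-2,5-dimethylthiolane is taken to give the (2R,3R) series, by analogy with the sense of its benzylidene transfer to aldehydes (recalled, not checked); if the annulation shows the opposite sense, the (2S,5S) sulfide is used with no other change.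

**Route**

Step 1
Reactants: 1 3,5-dihydroxybenzaldehyde
Product: 2 3,5-bis[(triisopropylsilyl)oxy]benzaldehyde
Conditions: TIPSCl (2.4 equiv), imidazole (5 equiv), DMF, 40 °C
Reagents that add atoms: triisopropylsilyl chloride (TIPSCl), CC(C)[Si](Cl)(C(C)C)C(C)C
Why: Imidazole-promoted silylation of phenols; TIPS ethers resist the amide bases, methoxide and mild acid met later and are removed by fluoride without touching the methyl ethers or the stilbene.

Step 2
Reactants: 2 3,5-bis[(triisopropylsilyl)oxy]benzaldehyde; 3 pentane-2,4-dione (acetylacetone)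
Product: 4 3-({3,5-bis[(triisopropylsilyl)oxy]phenyl}methylidene)pentane-2,4-dione
Conditions: piperidine (0.1 equiv), AcOH (0.1 equiv), toluene, 4 Å molecular sieves, 60 °C
Reagents that add atoms: none
Why: Knoevenagel condensation; the two acetyl groups are equivalent, so only one alkene isomer exists and the central carbon of acetylacetone is fixed as the future C3a.

Step 3
Reactants: 5 4-hydroxy-3-methoxybenzaldehyde (vanillin)
Product: 6 3-methoxy-4-[(triisopropylsilyl)oxy]benzaldehyde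
Conditions: TIPSCl (1.2 equiv), imidazole (2.5 equiv), DMF, 25 °C
Reagents that add atoms: triisopropylsilyl chloride (TIPSCl), CC(C)[Si](Cl)(C(C)C)C(C)C
Why: Imidazole-promoted silylation of the phenol, needed so that the later benzylic ylide cannot collapse to a quinone methide.

Step 4
Reactants: 6 3-methoxy-4-[(triisopropylsilyl)oxy]benzaldehyde
Product: 7 {3-methoxy-4-[(triisopropylsilyl)oxy]phenyl}methanol
Conditions: NaBH4 (0.5 equiv), THF/MeOH, 0 °C
Reagents that add atoms: none
Why: Chemoselective hydride reduction of the aryl aldehyde; the aryl silyl ether survives brief exposure at 0 °C.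

Step 5
Reactants: 7 {3-methoxy-4-[(triisopropylsilyl)oxy]phenyl}methanol
Product: 8 (2R,5R)-1-({3-methoxy-4-[(triisopropylsilyl)oxy]phenyl}methyl)-2,5-dimethylthiolan-1-ium trifluoromethanesulfonate
Conditions: (CF3SO2)2O (1.05 equiv), 2,6-lutidine (1.2 equiv), CH2Cl2, −78 °C; then (2R,5R)-2,5-dimethylthiolane (1.2 equiv), −78 to 0 °C
Reagents that add atoms: (2R,5R)-2,5-dimethylthiolane, C[C@@H]1CC[C@@H](C)S1; trifluoromethanesulfonic anhydride, O=S(=O)(OS(=O)(=O)C(F)(F)F)C(F)(F)F
Why: S-Alkylation of the sulfide by the benzylic triflate formed in situ (the para-silyloxy group makes it very reactive); the C2-symmetric sulfide has homotopic lone pairs, so a single sulfonium salt forms and sulfur is not a stereocentre.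

Step 6
Reactants: 9 methyl (2E)-3-(4-hydroxy-3-methoxyphenyl)prop-2-enoate (methyl ferulate)
Product: 10 methyl (2E)-3-{3-methoxy-4-[(triisopropylsilyl)oxy]phenyl}prop-2-enoate
Conditions: TIPSCl (1.2 equiv), imidazole (2.5 equiv), DMF, 25 °C
Reagents that add atoms: triisopropylsilyl chloride (TIPSCl), CC(C)[Si](Cl)(C(C)C)C(C)C
Why: Imidazole-promoted silylation of the phenol, which keeps the ester electrophilic under amide base (a phenoxide would deactivate it).

Step 7
Reactants: 4 3-({3,5-bis[(triisopropylsilyl)oxy]phenyl}methylidene)pentane-2,4-dione; 8 (2R,5R)-1-({3-methoxy-4-[(triisopropylsilyl)oxy]phenyl}methyl)-2,5-dimethylthiolan-1-ium trifluoromethanesulfonate; 10 methyl (2E)-3-{3-methoxy-4-[(triisopropylsilyl)oxy]phenyl}prop-2-enoate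
Product: 14 (2R,3R)-3-{3,5-bis[(triisopropylsilyl)oxy]phenyl}-2-{3-methoxy-4-[(triisopropylsilyl)oxy]phenyl}-6-[(E)-2-{3-methoxy-4-[(triisopropylsilyl)oxy]phenyl}ethenyl]-2,3-dihydro-1-benzofuran-4-ol, via sulfonium ylide 11 (not isolated), via acetyl dihydrofuran 12 (not isolated), via styryl 1,3-diketone 13 (not isolated)
Conditions: 8, LiN(SiMe3)2 (1.05 equiv), THF, −78 °C, then 4, −78 to −20 °C; LiN(SiMe3)2 (3 equiv), −78 °C, then 10, −78 to 0 °C; AcOH (20 equiv), 50 °C
Reagents that add atoms: none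
Why: Proposed new method: ylide 11 adds to the doubly activated alkene of 4 and the diketonate oxygen displaces the sulfide in a 5-exo SN2 step (sulfonium ylide [4+1] annulation, a known reaction of alkylidene 1,3-diketones) to give trans-12, the chiral sulfide fixing the ylide face so that C2 and C3 emerge R,R; in the same flask the lithium enolate of 12 is acylated by 10 (crossed Claisen condensation) to 13, and on acidification the vinylogous 2-methyl group (comparable to the reactive methyl of 2-methylchromones) closes onto the new ketone in a six-membered aldol and water is lost, so the benzene ring forms irreversibly with acylation at either methyl converging on the same arene; the closest known reaction types are ylide dihydrofuran annulations and Harris-type polyketide aldol aromatisations of 1,3,5-tricarbonyl chains.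

Step 8
Reactants: 14 (2R,3R)-3-{3,5-bis[(triisopropylsilyl)oxy]phenyl}-2-{3-methoxy-4-[(triisopropylsilyl)oxy]phenyl}-6-[(E)-2-{3-methoxy-4-[(triisopropylsilyl)oxy]phenyl}ethenyl]-2,3-dihydro-1-benzofuran-4-ol
Product: 15 (2R,3R)-3-(3,5-dihydroxyphenyl)-2-(4-hydroxy-3-methoxyphenyl)-6-[(E)-2-(4-hydroxy-3-methoxyphenyl)ethenyl]-2,3-dihydro-1-benzofuran-4-ol
Conditions: Bu4NF (4.4 equiv), AcOH (4.4 equiv), THF, 0 to 25 °C
Reagents that add atoms: none
Why: Fluoride-mediated cleavage of the four aryl silyl ethers, buffered with AcOH so that no free phenoxide can open the ring at C2 through a quinone methide; no stereocentre is touched.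

**Compound list**

1 | 3,5-dihydroxybenzaldehyde | O=Cc1cc(O)cc(O)c1 | starting material
2 | 3,5-bis[(triisopropylsilyl)oxy]benzaldehyde | O=Cc1cc(O[Si](C(C)C)(C(C)C)C(C)C)cc(O[Si](C(C)C)(C(C)C)C(C)C)c1 | intermediate
3 | pentane-2,4-dione (acetylacetone) | CC(=O)CC(C)=O | starting material
4 | 3-({3,5-bis[(triisopropylsilyl)oxy]phenyl}methylidene)pentane-2,4-dione | CC(=O)C(=Cc1cc(O[Si](C(C)C)(C(C)C)C(C)C)cc(O[Si](C(C)C)(C(C)C)C(C)C)c1)C(C)=O | intermediate
5 | 4-hydroxy-3-methoxybenzaldehyde (vanillin) | COc1cc(C=O)ccc1O | starting material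
6 | 3-methoxy-4-[(triisopropylsilyl)oxy]benzaldehyde | COc1cc(C=O)ccc1O[Si](C(C)C)(C(C)C)C(C)C | intermediate
7 | {3-methoxy-4-[(triisopropylsilyl)oxy]phenyl}methanol | COc1cc(CO)ccc1O[Si](C(C)C)(C(C)C)C(C)C | intermediate
8 | (2R,5R)-1-({3-methoxy-4-[(triisopropylsilyl)oxy]phenyl}methyl)-2,5-dimethylthiolan-1-ium trifluoromethanesulfonate | C[C@@H]1CC[C@@H](C)[S+]1Cc1ccc(O[Si](C(C)C)(C(C)C)C(C)C)c(OC)c1.[O-]S(=O)(=O)C(F)(F)F | intermediate
9 | methyl (2E)-3-(4-hydroxy-3-methoxyphenyl)prop-2-enoate (methyl ferulate) | COC(=O)/C=C/c1ccc(O)c(OC)c1 | starting material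
10 | methyl (2E)-3-{3-methoxy-4-[(triisopropylsilyl)oxy]phenyl}prop-2-enoate | COC(=O)/C=C/c1ccc(O[Si](C(C)C)(C(C)C)C(C)C)c(OC)c1 | intermediate
11 | [(2R,5R)-2,5-dimethylthiolan-1-ium-1-yl]{3-methoxy-4-[(triisopropylsilyl)oxy]phenyl}methanide (sulfonium ylide) | C[C@@H]1CC[C@@H](C)[S+]1[CH-]c1ccc(O[Si](C(C)C)(C(C)C)C(C)C)c(OC)c1 | intermediate
12 | 1-[(4R,5R)-4-{3,5-bis[(triisopropylsilyl)oxy]phenyl}-5-{3-methoxy-4-[(triisopropylsilyl)oxy]phenyl}-2-methyl-4,5-dihydrofuran-3-yl]ethan-1-one | CC(=O)C1=C(C)O[C@@H](c2ccc(O[Si](C(C)C)(C(C)C)C(C)C)c(OC)c2)[C@@H]1c3cc(O[Si](C(C)C)(C(C)C)C(C)C)cc(O[Si](C(C)C)(C(C)C)C(C)C)c3 | intermediate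
13 | (4E)-1-[(4R,5R)-4-{3,5-bis[(triisopropylsilyl)oxy]phenyl}-5-{3-methoxy-4-[(triisopropylsilyl)oxy]phenyl}-2-methyl-4,5-dihydrofuran-3-yl]-5-{3-methoxy-4-[(triisopropylsilyl)oxy]phenyl}pent-4-ene-1,3-dione | COc1cc(/C=C/C(=O)CC(=O)C2=C(C)O[C@@H](c3ccc(O[Si](C(C)C)(C(C)C)C(C)C)c(OC)c3)[C@@H]2c4cc(O[Si](C(C)C)(C(C)C)C(C)C)cc(O[Si](C(C)C)(C(C)C)C(C)C)c4)ccc1O[Si](C(C)C)(C(C)C)C(C)C | intermediate
14 | (2R,3R)-3-{3,5-bis[(triisopropylsilyl)oxy]phenyl}-2-{3-methoxy-4-[(triisopropylsilyl)oxy]phenyl}-6-[(E)-2-{3-methoxy-4-[(triisopropylsilyl)oxy]phenyl}ethenyl]-2,3-dihydro-1-benzofuran-4-ol | COc1cc(/C=C/c2cc(O)c3c(c2)O[C@@H](c4ccc(O[Si](C(C)C)(C(C)C)C(C)C)c(OC)c4)[C@@H]3c5cc(O[Si](C(C)C)(C(C)C)C(C)C)cc(O[Si](C(C)C)(C(C)C)C(C)C)c5)ccc1O[Si](C(C)C)(C(C)C)C(C)C | intermediate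
15 | (2R,3R)-3-(3,5-dihydroxyphenyl)-2-(4-hydroxy-3-methoxyphenyl)-6-[(E)-2-(4-hydroxy-3-methoxyphenyl)ethenyl]-2,3-dihydro-1-benzofuran-4-ol | COc1cc(/C=C/c2cc(O)c3c(c2)O[C@@H](c2ccc(O)c(OC)c2)[C@@H]3c2cc(O)cc(O)c2)ccc1O | target

**Step count and risks**

Total: 8 steps. Longest linear sequence: 5 steps (5 → 6 → 7 → 8 → 14 → 15).

Steps most likely to fail:

1. Step 7. Three events share one flask. The enantioselection of the ylide annulation is unproven for this acceptor, and the aldol closure of the 2-methyl group onto the diketone is the unprecedented link; opening of the dihydrofuran to a 4-pyranone is the likely side path. The fallback sets out from 12 and from 6 and returns at 14. Step 7 is quenched at −20 °C after the annulation and 12 is isolated, which also lets its enantiomeric purity be checked and raised by crystallisation. Ring A is then built at the aldehyde oxidation level and aromatised by oxidation instead of by loss of water. Wittig reaction of 6 with Ph3P=CHCHO in toluene at 80 °C gives the enal (2E)-3-{3-methoxy-4-[(triisopropylsilyl)oxy]phenyl}prop-2-enal F1. Aldol addition of the lithium enolate of 12 (LiN(SiMe3)2, THF, −78 °C) to F1 gives the β-hydroxy ketone (4E)-3-hydroxy-1-(dihydrofuran-3-yl)-5-arylpent-4-en-1-one F2. MsCl and excess Et3N dehydrate it to the dienone (2E,4E)-1-(dihydrofuran-3-yl)-5-arylpenta-2,4-dien-1-one F3. DBU in toluene at 80 °C closes the vinylogous 2-methyl group onto the enone (6-endo Michael addition) to give the 6-styryl-2,3,6,7-tetrahydro-1-benzofuran-4(5H)-one F4. Aerobic dehydrogenation with Pd(O2CCF3)2, 2-(dimethylamino)pyridine and TsOH under O2 in DMSO at 80 °C converts F4 into 14.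

2. Step 5. The para-silyloxybenzyl triflate may polymerise or alkylate the lutidine before the sulfide captures it, and the salt is a labile alkylating agent. The fallback sets out from 6 and returns at 11, making the ylide by carbene transfer instead of alkylation and deprotonation. Condensation of 6 with TsNHNH2 in THF gives the tosylhydrazone N'-[(E)-{3-methoxy-4-[(triisopropylsilyl)oxy]phenyl}methylidene]-4-methylbenzenesulfonohydrazide F5, and NaH converts it into the sodium salt of that tosylhydrazone F6. Warming F6 to 40 °C in 1,4-dioxane with BnEt3NCl, Rh2(OAc)4 (1 mol %), (2R,5R)-2,5-dimethylthiolane (now needed only in substoichiometric amount) and 4 releases the aryldiazomethane [4-(diazomethyl)-2-methoxyphenoxy]triisopropylsilane F7 slowly. The rhodium carbene formed from F7 is captured by the sulfide as ylide 11, which reacts with 4 as in step 7. A known competitor is dipolar addition of F7 to 4, held back by the slow release.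

3. Step 8. The free pentaphenol is air- and base-sensitive, can open at C2 through a quinone methide, and is hard to purify. The fallback sets out from 14 and returns at 15, exchanging the protecting groups through a stable, crystallisable derivative. CsF and Ac2O in DMF at 25 °C trap each phenoxide as it is released (the free C4 hydroxyl is acetylated as well) and give the pentaacetate 5-[(2R,3R)-4-acetoxy-2-(4-acetoxy-3-methoxyphenyl)-6-[(E)-2-(4-acetoxy-3-methoxyphenyl)ethenyl]-2,3-dihydro-1-benzofuran-3-yl]-1,3-phenylene diacetate F8. It is purified by crystallisation and deacetylated under near-neutral conditions (NH4OAc, MeOH/H2O, 25 °C) to 15.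

**Further compounds**

F1 | step 7 | (2E)-3-{3-methoxy-4-[(triisopropylsilyl)oxy]phenyl}prop-2-enal | O=C/C=C/c1ccc(O[Si](C(C)C)(C(C)C)C(C)C)c(OC)c1
F2 | step 7 | (4E)-1-[(4R,5R)-4-{3,5-bis[(triisopropylsilyl)oxy]phenyl}-5-{3-methoxy-4-[(triisopropylsilyl)oxy]phenyl}-2-methyl-4,5-dihydrofuran-3-yl]-3-hydroxy-5-{3-methoxy-4-[(triisopropylsilyl)oxy]phenyl}pent-4-en-1-one (both carbinol epimers) | COc1cc(/C=C/C(O)CC(=O)C2=C(C)O[C@@H](c3ccc(O[Si](C(C)C)(C(C)C)C(C)C)c(OC)c3)[C@@H]2c4cc(O[Si](C(C)C)(C(C)C)C(C)C)cc(O[Si](C(C)C)(C(C)C)C(C)C)c4)ccc1O[Si](C(C)C)(C(C)C)C(C)C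
F3 | step 7 | (2E,4E)-1-[(4R,5R)-4-{3,5-bis[(triisopropylsilyl)oxy]phenyl}-5-{3-methoxy-4-[(triisopropylsilyl)oxy]phenyl}-2-methyl-4,5-dihydrofuran-3-yl]-5-{3-methoxy-4-[(triisopropylsilyl)oxy]phenyl}penta-2,4-dien-1-one | COc1cc(/C=C/C=C/C(=O)C2=C(C)O[C@@H](c3ccc(O[Si](C(C)C)(C(C)C)C(C)C)c(OC)c3)[C@@H]2c4cc(O[Si](C(C)C)(C(C)C)C(C)C)cc(O[Si](C(C)C)(C(C)C)C(C)C)c4)ccc1O[Si](C(C)C)(C(C)C)C(C)C
F4 | step 7 | (2R,3R)-3-{3,5-bis[(triisopropylsilyl)oxy]phenyl}-2-{3-methoxy-4-[(triisopropylsilyl)oxy]phenyl}-6-[(E)-2-{3-methoxy-4-[(triisopropylsilyl)oxy]phenyl}ethenyl]-2,3,6,7-tetrahydro-1-benzofuran-4(5H)-one (both C6 epimers) | COc1cc(/C=C/C2CC(=O)C3=C(C2)O[C@@H](c4ccc(O[Si](C(C)C)(C(C)C)C(C)C)c(OC)c4)[C@@H]3c5cc(O[Si](C(C)C)(C(C)C)C(C)C)cc(O[Si](C(C)C)(C(C)C)C(C)C)c5)ccc1O[Si](C(C)C)(C(C)C)C(C)C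
F5 | step 5 | N'-[(E)-{3-methoxy-4-[(triisopropylsilyl)oxy]phenyl}methylidene]-4-methylbenzenesulfonohydrazide | COc1cc(/C=N/NS(=O)(=O)c2ccc(C)cc2)ccc1O[Si](C(C)C)(C(C)C)C(C)C
F6 | step 5 | sodium salt of N'-[(E)-{3-methoxy-4-[(triisopropylsilyl)oxy]phenyl}methylidene]-4-methylbenzenesulfonohydrazide | COc1cc(/C=N/[N-]S(=O)(=O)c2ccc(C)cc2)ccc1O[Si](C(C)C)(C(C)C)C(C)C.[Na+]
F7 | step 5 | [4-(diazomethyl)-2-methoxyphenoxy]triisopropylsilane | COc1cc(C=[N+]=[N-])ccc1O[Si](C(C)C)(C(C)C)C(C)C
F8 | step 8 | 5-[(2R,3R)-4-acetoxy-2-(4-acetoxy-3-methoxyphenyl)-6-[(E)-2-(4-acetoxy-3-methoxyphenyl)ethenyl]-2,3-dihydro-1-benzofuran-3-yl]-1,3-phenylene diacetate | COc1cc(/C=C/c2cc(OC(C)=O)c3c(c2)O[C@@H](c4ccc(OC(C)=O)c(OC)c4)[C@@H]3c5cc(OC(C)=O)cc(OC(C)=O)c5)ccc1OC(C)=O
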